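**Plan**

- Cuts: the side-chain bond C2'–C3' on C3 and the ring-B bond C1–C2 fall in one event (1,6-addition of a C14 Grignard reagent to a 3-vinylacrylate on C3a, then acylation of the dienolate carbon C2 by the C7a carbonyl). Before that come C3–vinyl (enol triflate, Stille) and the ring-A bonds C4–C3a and C7–C7a (Diels–Alder with maleic anhydride).
- Feature used: ring B is a vinylogous β-keto ester, C1(=O)–C2(CO2Me)=C3–C1'H2–C2'H2–. C2' is the δ-carbon of the C2 ester and C2 lies 1,5 to C1, so one nucleophile arriving at C2' can also close ring B.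
- Helper ring (not in the target): the C7a carbonyl is held as a cis γ-lactone with the C7 carbon (C7–CH2–O–C1=O). It tells the two maleic carbonyls apart, serves as the acyl donor of the ring closure and is opened by it; the freed CH2OH is oxidized to the C7 acid at the end.
- Forward order: C16 keto ester → (E,E)-dienol → ring A with lactone → C3a acid turned into the vinylacrylate → chain joined and ring B closed → acid.
- Stereochemistry: the endo Diels–Alder of the (E,E)-diene sets C4, C3a, C7a and C7 all-cis at once. The absolute configuration comes from resolution of the lactone acid. No later step touches the four centres.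

Key step: step 10

Assumption: locants in the plan follow the indene numbering of the target (C1 ketone, C2 ester, C3 and C5 hexadecyl, C4 ester, C7 acid); the target is (3aR,4R,7R,7aS) with all four ring hydrogens on one face; racemates are written as the two enantiomers joined by a dot.

**Step 1**
Reactants: 1 methyl acetoacetate; 2 1-bromopentadecane
Product: 3 methyl 3-oxononadecanoate
Conditions: NaH (1.1 equiv), THF, 0 °C; n-BuLi (1.05 equiv), 0 °C; then 2, 0 °C → rt; aq NH4Cl
Reagents that add atoms: none
Why: dianion alkylation of a β-keto ester, in which the more basic terminal carbanion is alkylated by the primary bromide; no stereocentre is formed.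

**Step 2**
Reactants: 3 methyl 3-oxononadecanoate
Product: 4 methyl (2E)-3-{[(trifluoromethyl)sulfonyl]oxy}nonadec-2-enoate
Conditions: Tf2O (1.3 equiv), aq Me4NOH, hexanes, 5 °C
Reagents that add atoms: triflic anhydride, O=S(=O)(OS(=O)(=O)C(F)(F)F)C(F)(F)F
Why: O-sulfonylation of the β-keto ester enolate; with the non-coordinating Me4N+ counter-ion the open, non-chelated enolate should give the (E)-enol triflate (OTf trans to CO2Me), the geometry that later places the ester on the outside of the diene.

**Step 3**
Reactants: 5 prop-2-yn-1-ol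
Product: 6 (2E)-3-(tributylstannyl)prop-2-en-1-ol
Conditions: Bu3SnH, AIBN (cat.), neat, 80 °C; chromatography
Reagents that add atoms: tributyltin hydride, CCCC[SnH](CCCC)CCCC
Why: radical hydrostannylation of a terminal alkyne, which under thermal equilibrating conditions should favour the (E)-β-stannyl allylic alcohol, separable from minor isomers.

**Step 4**
Reactants: 4 methyl (2E)-3-{[(trifluoromethyl)sulfonyl]oxy}nonadec-2-enoate; 6 (2E)-3-(tributylstannyl)prop-2-en-1-ol
Product: 7 methyl (2E,4E)-3-hexadecyl-6-hydroxyhexa-2,4-dienoate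
Conditions: Pd(PPh3)4 (5 mol%), LiCl (3 equiv), THF, 60 °C
Reagents that add atoms: none
Why: Stille coupling with retention at both sp2 partners, so the (2E,4E)-diene with CO2Me and CH2OH both on the outside should result.

**Step 5**
Reactants: 7 methyl (2E,4E)-3-hexadecyl-6-hydroxyhexa-2,4-dienoate; 8 maleic anhydride
Product: 10 racemic lactone acid rac-(3aR,4R,5R,7aR)-6-hexadecyl-5-(methoxycarbonyl)-3-oxo-1,3,3a,4,5,7a-hexahydro-2-benzofuran-4-carboxylic acid, via Diels–Alder anhydride 9 (not isolated)
Conditions: toluene, BHT (cat.), 110 °C, sealed tube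
Reagents that add atoms: none
Why: tandem Diels–Alder/lactonization of a 2,4-dienol with maleic anhydride, in which the endo addition of the cis dienophile to the (E,E)-diene puts C4, C3a, C7a and C7 all-cis and the cis CH2OH then opens the nearer anhydride carbonyl to the γ-lactone, leaving the C3a carboxyl free (the same cis-fused product is expected if esterification precedes an intramolecular endo cycloaddition).

**Step 6**
Reactants: 10 racemic lactone acid
Product: 11 (3aR,4R,5R,7aR)-6-hexadecyl-5-(methoxycarbonyl)-3-oxo-1,3,3a,4,5,7a-hexahydro-2-benzofuran-4-carboxylic acid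
Conditions: 1-phenylethylamine (1 equiv, used as whichever enantiomer delivers 11), EtOH/EtOAc, recrystallization of the less soluble salt; then 1 M HCl, EtOAc
Reagents that add atoms: none
Why: classical resolution through diastereomeric ammonium carboxylate salts (the enantiomer of the amine is chosen so that the salt of the wanted acid is the less soluble one; the configuration is to be secured by X-ray analysis of the salt).

**Step 7**
Reactants: 11 (3aR,4R,5R,7aR)-lactone acid
Product: 13 methyl (3aR,4R,5R,7aR)-6-hexadecyl-4-(3-methoxy-3-oxopropanoyl)-3-oxo-1,3,3a,4,5,7a-hexahydro-2-benzofuran-5-carboxylate, via acyl imidazolide 12 (not isolated)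
Conditions: CDI, THF, rt; then MeO2CCH2CO2K, MgCl2, Et3N, MeCN, rt → 40 °C; 1 M HCl work-up
Reagents that add atoms: methyl potassium malonate, COC(=O)CC(=O)[O-].[K+]
Why: Masamune–Brooks homologation, in which the acyl imidazolide acylates the magnesium enolate of the malonate half ester and decarboxylation gives the β-keto ester under near-neutral conditions, so the α-stereocentre C3a and the lactone should survive.

**Step 8**
Reactants: 13 β-keto ester lactone
Product: 14 methyl (3aR,4R,5R,7aR)-6-hexadecyl-4-[(1Z)-3-methoxy-3-oxo-1-{[(trifluoromethyl)sulfonyl]oxy}prop-1-en-1-yl]-3-oxo-1,3,3a,4,5,7a-hexahydro-2-benzofuran-5-carboxylate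
Conditions: Tf2O (1.2 equiv), i-Pr2NEt (1.5 equiv), LiOTf (1.5 equiv), CH2Cl2, −78 → 0 °C
Reagents that add atoms: triflic anhydride, O=S(=O)(OS(=O)(=O)C(F)(F)F)C(F)(F)F
Why: enol triflation by soft enolization of the 1,3-dicarbonyl unit (lithium chelate, hence Z); the amine base deprotonates only C2 and the fast O-sulfonylation at low temperature leaves no time for C-acylation by the lactone (the enol geometry has no consequence later).

**Step 9**
Reactants: 14 enol triflate
Product: 15 methyl (3aS,4R,5R,7aR)-6-hexadecyl-4-[(3E)-5-methoxy-5-oxopenta-1,3-dien-3-yl]-3-oxo-1,3,3a,4,5,7a-hexahydro-2-benzofuran-5-carboxylate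
Conditions: Pd(PPh3)4 (5 mol%), LiCl (3 equiv), BHT, THF, 60 °C
Reagents that add atoms: tributyl(vinyl)stannane, C=C[Sn](CCCC)(CCCC)CCCC
Why: Stille vinylation of a β-triflyloxy enoate under neutral conditions, which should keep the lactone and all four stereocentres intact (the descriptor at C3a changes only through the CIP priorities).

**Step 10**
Reactants: 15 lactone dienoate; 16 tetradecylmagnesium chloride
Product: 19 dimethyl (3aR,4R,7R,7aS)-3,5-dihexadecyl-7-(hydroxymethyl)-1-oxo-3a,4,7,7a-tetrahydro-1H-indene-2,4-dicarboxylate, via magnesium dienolate 17 (not isolated), via deconjugated keto ester 18 (not isolated)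
Conditions: 16 (1.3 equiv, slow addition), CuBr·SMe2 (10 mol%), CH2Cl2/THF, −78 → 0 °C; AcOH quench; then Et3N (0.2 equiv), CH2Cl2, rt
Reagents that add atoms: none
Why: Proposed new method: the copper-catalysed Grignard reagent should add to the unhindered terminal CH2 of the 3-substituted penta-2,4-dienoate (1,6-addition) to give magnesium ester dienolate 17, whose α-carbon C2 lies 1,5 to the lactone carbonyl held cis on C7a and attacks it in a 5-exo-trig (enolexo) Dieckmann-type acyl substitution that closes ring B and expels the C7 CH2O− group, which at once deprotonates the new β-keto ester (18, held as its chelate) and makes the closure irreversible. The closest known reaction types are the Cu-catalysed 1,6-addition of Grignard reagents to 2,4-dienoates and conjugate-addition/Dieckmann (Michael-initiated ring-closure) cascades, whose union on a dienoate remains to be shown. No new stereocentre is formed: C3a and C7a come from step 5 and their cis appendages enforce the cis ring fusion. Three selectivities are needed: 1,6 over 1,4 and 1,2 (the β-carbon C3 is fully substituted and the Cu-catalysed reagent leaves esters alone at −78 °C), α- over γ-acylation of the dienolate (metal ester dienolates react at the α-carbon, and only α-attack gives a β-keto ester that can be deprotonated), and lactone over the C4 methyl ester (a γ-lactone, as an s-cis ester, is typically a far better acyl donor than an open-chain methyl ester). After the acidic quench the catalytic amine should move the C3=C1' double bond into the ring (C2=C3), the tetrasubstituted enone flanked by two carbonyls being the expected thermodynamic tautomer.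

**Step 11**
Reactants: 19 hydroxymethyl hydrindenone
Product: 20 (3aR,4R,7R,7aS)-3,5-dihexadecyl-2,4-bis(methoxycarbonyl)-1-oxo-3a,4,7,7a-tetrahydro-1H-indene-7-carboxylic acid (CNP0252450.3)
Conditions: TEMPO (0.2 equiv), PhI(OAc)2 (2.5 equiv), CH2Cl2/H2O (2:1), rt
Reagents that add atoms: water, O
Why: oxoammonium (TEMPO) oxidation of the primary alcohol through the aldehyde hydrate to the acid under weakly acidic conditions that should not enolize C7, while the alkene and the enone are inert to the oxidant.

**Compound list**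

1 | methyl acetoacetate | CC(=O)CC(=O)OC | starting material
2 | 1-bromopentadecane | CCCCCCCCCCCCCCCBr | starting material
3 | methyl 3-oxononadecanoate | CCCCCCCCCCCCCCCCC(=O)CC(=O)OC | intermediate
4 | methyl (2E)-3-{[(trifluoromethyl)sulfonyl]oxy}nonadec-2-enoate | CCCCCCCCCCCCCCCC/C(OS(=O)(=O)C(F)(F)F)=C\C(=O)OC | intermediate
5 | prop-2-yn-1-ol | C#CCO | starting material
6 | (2E)-3-(tributylstannyl)prop-2-en-1-ol | CCCC[Sn](CCCC)(CCCC)/C=C/CO | intermediate
7 | methyl (2E,4E)-3-hexadecyl-6-hydroxyhexa-2,4-dienoate | COC(=O)/C=C(\CCCCCCCCCCCCCCCC)/C=C/CO | intermediate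
8 | maleic anhydride | O=C1OC(=O)C=C1 | starting material
9 | rac-methyl (3aR,4R,7R,7aR)-5-hexadecyl-7-(hydroxymethyl)-1,3-dioxo-1,3,3a,4,7,7a-hexahydro-2-benzofuran-4-carboxylate (Diels–Alder anhydride, all ring H cis, not isolated) | CCCCCCCCCCCCCCCCC1=C[C@@H](CO)[C@H]2C(=O)OC(=O)[C@H]2[C@H]1C(=O)OC.CCCCCCCCCCCCCCCCC1=C[C@H](CO)[C@@H]2C(=O)OC(=O)[C@@H]2[C@@H]1C(=O)OC | intermediate
10 | rac-(3aR,4R,5R,7aR)-6-hexadecyl-5-(methoxycarbonyl)-3-oxo-1,3,3a,4,5,7a-hexahydro-2-benzofuran-4-carboxylic acid (racemic lactone acid, all ring H cis) | CCCCCCCCCCCCCCCCC1=C[C@H]2COC(=O)[C@H]2[C@@H](C(=O)O)[C@H]1C(=O)OC.CCCCCCCCCCCCCCCCC1=C[C@@H]2COC(=O)[C@@H]2[C@H](C(=O)O)[C@@H]1C(=O)OC | intermediate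
11 | (3aR,4R,5R,7aR)-6-hexadecyl-5-(methoxycarbonyl)-3-oxo-1,3,3a,4,5,7a-hexahydro-2-benzofuran-4-carboxylic acid | CCCCCCCCCCCCCCCCC1=C[C@H]2COC(=O)[C@H]2[C@@H](C(=O)O)[C@H]1C(=O)OC | intermediate
12 | methyl (3aR,4R,5R,7aR)-6-hexadecyl-4-(1H-imidazol-1-ylcarbonyl)-3-oxo-1,3,3a,4,5,7a-hexahydro-2-benzofuran-5-carboxylate (acyl imidazolide, not isolated) | CCCCCCCCCCCCCCCCC1=C[C@H]2COC(=O)[C@H]2[C@@H](C(=O)n3ccnc3)[C@H]1C(=O)OC | intermediate
13 | methyl (3aR,4R,5R,7aR)-6-hexadecyl-4-(3-methoxy-3-oxopropanoyl)-3-oxo-1,3,3a,4,5,7a-hexahydro-2-benzofuran-5-carboxylate | CCCCCCCCCCCCCCCCC1=C[C@H]2COC(=O)[C@H]2[C@@H](C(=O)CC(=O)OC)[C@H]1C(=O)OC | intermediate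
14 | methyl (3aR,4R,5R,7aR)-6-hexadecyl-4-[(1Z)-3-methoxy-3-oxo-1-{[(trifluoromethyl)sulfonyl]oxy}prop-1-en-1-yl]-3-oxo-1,3,3a,4,5,7a-hexahydro-2-benzofuran-5-carboxylate | CCCCCCCCCCCCCCCCC1=C[C@H]2COC(=O)[C@H]2[C@@H](/C(OS(=O)(=O)C(F)(F)F)=C/C(=O)OC)[C@H]1C(=O)OC | intermediate
15 | methyl (3aS,4R,5R,7aR)-6-hexadecyl-4-[(3E)-5-methoxy-5-oxopenta-1,3-dien-3-yl]-3-oxo-1,3,3a,4,5,7a-hexahydro-2-benzofuran-5-carboxylate | CCCCCCCCCCCCCCCCC1=C[C@H]2COC(=O)[C@H]2[C@@H](/C(C=C)=C/C(=O)OC)[C@H]1C(=O)OC | intermediate
16 | tetradecylmagnesium chloride | CCCCCCCCCCCCCC[Mg]Cl | starting material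
17 | chloromagnesium ester dienolate of the 1,6-adduct (C2=C(OMe)OMgCl, C3=C1'; lactone intact; not isolated) | CCCCCCCCCCCCCCCCC1=C[C@H]2COC(=O)[C@H]2[C@@H](C(=CCCCCCCCCCCCCCCC)C=C(OC)O[Mg]Cl)[C@H]1C(=O)OC | intermediate
18 | dimethyl (3aR,4R,7R,7aS)-5-hexadecyl-3-hexadecylidene-7-(hydroxymethyl)-1-oxo-2,3,3a,4,7,7a-hexahydro-1H-indene-2,4-dicarboxylate (deconjugated keto ester, held as its magnesium chelate until the quench; not isolated) | CCCCCCCCCCCCCCCCC1=C[C@@H](CO)[C@H]2C(=O)C(C(=O)OC)C(=CCCCCCCCCCCCCCCC)[C@H]2[C@H]1C(=O)OC | intermediate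
19 | dimethyl (3aR,4R,7R,7aS)-3,5-dihexadecyl-7-(hydroxymethyl)-1-oxo-3a,4,7,7a-tetrahydro-1H-indene-2,4-dicarboxylate | CCCCCCCCCCCCCCCCC1=C[C@@H](CO)[C@H]2C(=O)C(C(=O)OC)=C(CCCCCCCCCCCCCCCC)[C@H]2[C@H]1C(=O)OC | intermediate
20 | (3aR,4R,7R,7aS)-3,5-dihexadecyl-2,4-bis(methoxycarbonyl)-1-oxo-3a,4,7,7a-tetrahydro-1H-indene-7-carboxylic acid (CNP0252450.3) | CCCCCCCCCCCCCCCCC1=C[C@@H](C(=O)O)[C@H]2C(=O)C(C(=O)OC)=C(CCCCCCCCCCCCCCCC)[C@H]2[C@H]1C(=O)OC | target

**Step count and risks**

Total steps: 11. Longest linear sequence: 10 (steps 1, 2, 4–11); step 3 is a one-step side branch.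

Steps most likely to fail:

1. Step 10 (proposed new method). What may go wrong: acyl transfer to the wrong carbonyl (the dienolate closing onto the C4 methyl ester), γ- instead of α-acylation, or attack of the Grignard reagent on the lactone before the conjugate addition. Fallback with known reactions, the cascade taken apart: from 15 the same Cu-catalysed 1,6-addition of 16 is run with Me3SiCl in the flask at −78 °C, so that the dienolate is silylated as it forms and cannot acylate. This gives the silyl ketene acetal F1, which dilute acid turns into the β,γ-unsaturated ester F2 with the lactone intact. F2 is then closed in a separate Dieckmann condensation (LiHMDS, THF, −78 → 0 °C, deprotonation of the unhindered C2 methylene; TiCl4/Bu3N soft enolization as the variant) and equilibrated with catalytic Et3N, which comes back to the route at 19.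

2. Step 5. What may go wrong: slow cycloaddition of the acceptor-substituted diene, so that esterification of the alcohol by the anhydride and an intramolecular cycloaddition of lower endo preference take over, or polymerization of the diene. Fallback: from 7 the alcohol is silylated (TBSCl, imidazole, CH2Cl2) to the silyl ether F3, which can react with 8 only intermolecularly (xylene, 130 °C, or high pressure at rt) to give the racemic endo anhydride F4. HF·pyridine in MeCN removes the silyl group and the freed cis CH2OH lactonizes onto the neighbouring anhydride carbonyl, which comes back to the route at 10.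

3. Step 6. What may go wrong: no selective crystallization (waxy, soap-like salts of a C16 acid, or co-crystallization of both diastereomeric salts). Fallback: from 10 the enantiomers are separated by preparative chromatography on a chiral stationary phase (SFC, immobilized amylose carbamate, CO2/MeOH with formic acid); this makes no new compound (entry F0) and comes back to the route at 11.

**Further compounds**

F1 | step 10 | methyl (3aS,4R,5R,7aR)-6-hexadecyl-4-{1-methoxy-1-[(trimethylsilyl)oxy]nonadeca-1,3-dien-3-yl}-3-oxo-1,3,3a,4,5,7a-hexahydro-2-benzofuran-5-carboxylate (silyl ketene acetal of the 1,6-adduct) | CCCCCCCCCCCCCCCCC1=C[C@H]2COC(=O)[C@H]2[C@@H](C(=CCCCCCCCCCCCCCCC)C=C(OC)O[Si](C)(C)C)[C@H]1C(=O)OC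
F2 | step 10 | methyl (3aS,4R,5R,7aR)-6-hexadecyl-4-(1-methoxy-1-oxononadec-3-en-3-yl)-3-oxo-1,3,3a,4,5,7a-hexahydro-2-benzofuran-5-carboxylate (β,γ-unsaturated ester) | CCCCCCCCCCCCCCCCC1=C[C@H]2COC(=O)[C@H]2[C@@H](C(=CCCCCCCCCCCCCCCC)CC(=O)OC)[C@H]1C(=O)OC
F3 | step 5 | methyl (2E,4E)-6-{[tert-butyl(dimethyl)silyl]oxy}-3-hexadecylhexa-2,4-dienoate | COC(=O)/C=C(\CCCCCCCCCCCCCCCC)/C=C/CO[Si](C)(C)C(C)(C)C
F4 | step 5 | rac-methyl (3aR,4R,7R,7aR)-7-({[tert-butyl(dimethyl)silyl]oxy}methyl)-5-hexadecyl-1,3-dioxo-1,3,3a,4,7,7a-hexahydro-2-benzofuran-4-carboxylate | CCCCCCCCCCCCCCCCC1=C[C@@H](CO[Si](C)(C)C(C)(C)C)[C@H]2C(=O)OC(=O)[C@H]2[C@H]1C(=O)OC.CCCCCCCCCCCCCCCCC1=C[C@H](CO[Si](C)(C)C(C)(C)C)[C@@H]2C(=O)OC(=O)[C@@H]2[C@@H]1C(=O)OC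
F0 | step 6 | none | none
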